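The data are simulated from invented constants, noise included.

Start with a subtraction: if impurity removes second catalyst one for one, less remains to work than was charged.

| setting | green | ochre | red | flask |
|---|---|---|---|---|
| substrate | 6 mM | 9 mM | 12 mM | 12 mM |
| reagent | 1.3 equiv | 1.3 equiv | 1.3 equiv | 1.30 equiv |
| free catalyst | 0.69 mol% | 0.69 mol% | 0.69 mol% | 0.69 mol% |
| second catalyst | 0.1 mol% | 0.1 mol% | 0.2 mol% | 0.1 mol% |
| added ligand | 0.26 mM | 0.26 mM | 0.26 mM | 0.26 mM |
| impurity | 4.8 µM | 4.8 µM | 4.8 µM | 4.8 µM |
| remark | run made earlier | run made earlier | run made earlier |  |

| run | time / min | product / % |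
|---|---|---|
| green | 0.500 | 5 |
| green | 0.833 | 1 |
| green | 1.33 | 4 |
| green | 2.00 | 3 |
| green | 4.00 | 14 |
| green | 6.00 | 16 |
| ochre | 1.00 | 7 |
| ochre | 2.00 | 20 |
| ochre | 3.00 | 24 |
| ochre | 4.00 | 35 |
| ochre | 5.00 | 42 |
| ochre | 6.00 | 49 |
| red | 1.33 | 48 |
| red | 2.50 | 77 |
| red | 4.00 | 93 |
| red | 5.00 | 98 |
| red | 6.00 | 98 |

(scatter of a reading: 2 percentage points)

- "the catalyst" is free catalyst with its forms; second catalyst is a second catalyst
- what has left substrate counts as converted, also if it is not yet product

1. apparent order in reagent when 10% of the substrate are converted (percent change of the rate of making product for one percent more reagent charged)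
2. apparent order in free catalyst when 10% of the substrate are converted (percent change of the rate of making product for one percent more free catalyst charged)
3. factor on the rate of making product when 10% of the substrate are converted if free catalyst is charged twice over

On that supposition, 60.0% of the second catalyst charged to the flask outlasts the impurity; this fraction is the working share. The same subtraction gives 80.0% in red, 46.7% in ochre and 20.0% in green. It holds neither reagent nor free catalyst, so it gives no number for the orders, but it does give a clock for product.

Read as pseudo-first-order, red's reading at 2.50 min gives 0.588 min⁻¹. If this constant follows the working amount, meaning share times second catalyst charged, the flask runs at 0.220 min⁻¹, ochre at 0.129 min⁻¹ and green at 0.0367 min⁻¹.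

The ladder of time constants, fastest first, is then red at 1.70 min, the flask at 4.54 min, ochre at 7.78 min and green at 27.2 min. Red has 93% product by 4.00 min, while green has 16% at 6.00 min, a time shorter than green's time constant. My own reckoning puts the flask between them, at 66.8% product after 5.00 min.

The forecast gave 0.05 for the order in reagent, 0.25 for the order in free catalyst and a factor of 1.2 on doubling, with the words “so the reagent order is near zero”.

The flask gives 0.50, 0.21 and 1.16.

    substrate + free catalyst → free catalyst + open intermediate (k = 2800 M⁻¹ s⁻¹)
    second catalyst + open intermediate ⇌ catalyst intermediate (K = 700 M⁻¹, k = 3200 M⁻¹ s⁻¹)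
    reagent + catalyst intermediate → second catalyst + product (k = 500 M⁻¹ s⁻¹)
    free catalyst + added ligand ⇌ idle complex, settled at all times (K = 25000 M⁻¹)
    second catalyst + impurity → spent catalyst (k = 71000 M⁻¹ s⁻¹)

In the flask, spent catalyst stands at 40.0% of the second catalyst charged at 1.00 min, against the 40.0% of the charge that lies outside the working share, and product stands at 66.5% after 5.00 min, against the clock's 66.8%. On ochre the same clock gives 53.8% at 6.00 min, and the reading there is 49%. The path from second catalyst + impurity to spent catalyst has the largest single effect on the flask's order in free catalyst: the same run without that path gives 0.0047 in place of 0.21.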